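**Plan**
- Retrosynthesis: cut C12–C13 and C11=C12 (cross-coupling, borylolefination), take the esters and the 7,8-diol back to a ring B 7-en-6-one and the C4 methyl back to a ring A 2-en-4-one. Then cut C5–C10 and C2–C3 of this decalin bis-enone in one Michael/aldol-condensation event.
- Enabling feature: C5 lies between C4 and C6. As a 2-methyl-1,3-diketone carbon it attacks C10, the β-carbon of an enal C10=C1–C2HO on C9, and the C4 acetyl methyl (C3) then condenses with C2. A Z C7=C8 enone keeps C5 within reach of C10.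
- Forward: C9 stereocentre, then its three arms (Z-enone/diketone tether, enal, CH2OTBS), then ring B and ring A in the key step, then ring A triflate/methyl, ring B reduction, osmylation and acylations, side chain last.
- Stereochemistry: C9 from a Sharpless epoxide with inversion in a 1,2-shift; C10 and C5 in the key step; C6 by hydride anti to the C5 methyl; C7/C8 by osmylation of the lower face; E C11=C12 from the chromium olefination.

Key step: step 10

Remark: clerodane numbering is used (ring A = C1–C5, C10; ring B = C5–C10; C17 on C8, C18 on C4, C19 on C5, C20 on C9; side chain C11–C16). "Upper face" is the face of the C5 methyl. Compounds 1, 5, 7, 11, 28 and all reagents are taken as commercial. Stereocentres and the alkene geometry that are erased later (in 6–14) are carried as mixtures.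

Step 1
Reactants: 1 (E)-3-methylpent-2-en-4-yn-1-ol
Product: 2 [(2R,3R)-3-ethynyl-3-methyloxiran-2-yl]methanol
Conditions: Ti(OiPr)4 (10 mol%), D-(−)-diethyl tartrate (12 mol%), t-BuOOH, 4 Å MS, CH2Cl2, −20 °C
Reagents that add atoms: tert-butyl hydroperoxide, CC(C)(C)OO
Why: Katsuki–Sharpless asymmetric epoxidation of an E-3,3-disubstituted allylic alcohol; D-(−)-tartrate should deliver oxygen to the face that gives the (2R,3R)-epoxide (mirror image of the L-tartrate outcome for this substitution pattern), which fixes the carbon that becomes C9.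

Step 2
Reactants: 2 [(2R,3R)-3-ethynyl-3-methyloxiran-2-yl]methanol
Product: 3 tert-butyl{[(2R,3R)-3-ethynyl-3-methyloxiran-2-yl]methoxy}dimethylsilane
Conditions: TBSCl, imidazole, DMF, 0 °C to rt
Reagents that add atoms: tert-butyldimethylsilyl chloride, CC(C)(C)[Si](C)(C)Cl
Why: Routine silylation of a primary alcohol; it supplies the siloxymethyl group that migrates in step 3 and no stereocentre is touched.

Step 3
Reactants: 3 tert-butyl{[(2R,3R)-3-ethynyl-3-methyloxiran-2-yl]methoxy}dimethylsilane
Product: 4 (2R)-2-{[(tert-butyldimethylsilyl)oxy]methyl}-2-methylbut-3-ynal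
Conditions: MeAl(OAr)2 (Ar = 4-bromo-2,6-di-tert-butylphenyl), CH2Cl2, −78 °C
Reagents that add atoms: none
Why: Lewis-acid-promoted rearrangement of a 2,3-epoxy silyl ether (semipinacol-type 1,2-shift): the epoxide opens at the tertiary propargylic carbon and the siloxymethyl group migrates anti to the leaving oxygen, so the quaternary centre (C9) should form with inversion and full chirality transfer.

Step 4
Reactants: 4 (2R)-2-{[(tert-butyldimethylsilyl)oxy]methyl}-2-methylbut-3-ynal; 5 (1,3-dioxolan-2-ylmethyl)triphenylphosphonium bromide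
Product: 6 tert-butyl{[(2R)-2-[2-(1,3-dioxolan-2-yl)ethenyl]-2-methylbut-3-yn-1-yl]oxy}dimethylsilane (E/Z mixture)
Conditions: KOtBu, THF, 0 °C; then 4, 0 °C to rt
Reagents that add atoms: none
Why: Wittig two-carbon homologation of a non-enolisable aldehyde with a reactive ylide, giving the enal arm (C10=C1–C2) in protected form; the alkene geometry is corrected in step 8.

Step 5
Reactants: 6 tert-butyl{[(2R)-2-[2-(1,3-dioxolan-2-yl)ethenyl]-2-methylbut-3-yn-1-yl]oxy}dimethylsilane; 7 N-methoxy-N-methylpropanamide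
Product: 9 (6R)-6-{[(tert-butyldimethylsilyl)oxy]methyl}-8-(1,3-dioxolan-2-yl)-6-methyloct-7-en-4-yn-3-one, via lithium acetylide 8 (not isolated)
Conditions: n-BuLi, THF, −78 °C; then 7, −78 to 0 °C; aq NH4Cl
Reagents that add atoms: none
Why: Acylation of a lithium acetylide by a Weinreb amide, whose chelated tetrahedral intermediate prevents over-addition; this attaches C6, C5 and C19.

Step 6
Reactants: 9 (6R)-6-{[(tert-butyldimethylsilyl)oxy]methyl}-8-(1,3-dioxolan-2-yl)-6-methyloct-7-en-4-yn-3-one
Product: 10 (4Z,6R)-6-{[(tert-butyldimethylsilyl)oxy]methyl}-8-(1,3-dioxolan-2-yl)-5,6-dimethylocta-4,7-dien-3-one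
Conditions: Me2CuLi (from CuI and 2 MeLi), Et2O, −78 °C; MeOH then aq NH4Cl at −78 °C
Reagents that add atoms: lithium dimethylcuprate, C[Cu-]C.[Li+]
Why: Conjugate addition of a cuprate to an ynone; the methyl (C17) adds to C8 and cold protonation of the alkenylcopper/allenolate from the side of the small methyl group should leave the carbonyl cis to the bulky C9 substituent (Z).

Step 7
Reactants: 10 (4Z,6R)-6-{[(tert-butyldimethylsilyl)oxy]methyl}-8-(1,3-dioxolan-2-yl)-5,6-dimethylocta-4,7-dien-3-one; 11 acetaldehyde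
Product: 13 (5Z,7R)-7-{[(tert-butyldimethylsilyl)oxy]methyl}-9-(1,3-dioxolan-2-yl)-2-hydroxy-3,6,7-trimethylnona-5,8-dien-4-one, via lithium enolate 12 (not isolated)
Conditions: LDA, THF, −78 °C; then 11, −78 °C; aq NH4Cl
Reagents that add atoms: none
Why: Kinetic α′-deprotonation of the ethyl enone and aldol addition bring in C4 and C3; the two new stereocentres are erased by steps 9 and 10.

Step 8
Reactants: 13 (5Z,7R)-7-{[(tert-butyldimethylsilyl)oxy]methyl}-9-(1,3-dioxolan-2-yl)-2-hydroxy-3,6,7-trimethylnona-5,8-dien-4-one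
Product: 14 (2E,4R,5Z)-4-{[(tert-butyldimethylsilyl)oxy]methyl}-9-hydroxy-4,5,8-trimethyl-7-oxodeca-2,5-dienal
Conditions: PPTS (cat.), acetone–H2O (10:1), rt to 40 °C
Reagents that add atoms: water, O
Why: Mild acetal hydrolysis through an allylic oxocarbenium ion, in which rotation about C10–C1 should equilibrate the arm to the E-enal; PPTS is too weak to cleave the primary TBS ether or isomerise the Z-enone.

Step 9
Reactants: 14 (2E,4R,5Z)-4-{[(tert-butyldimethylsilyl)oxy]methyl}-9-hydroxy-4,5,8-trimethyl-7-oxodeca-2,5-dienal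
Product: 15 (2E,4R,5Z)-4-{[(tert-butyldimethylsilyl)oxy]methyl}-4,5,8-trimethyl-7,9-dioxodeca-2,5-dienal
Conditions: Dess–Martin periodinane, NaHCO3, CH2Cl2, 0 °C to rt; used at once
Reagents that add atoms: none
Why: Dess–Martin oxidation of the β-hydroxy ketone to the 1,3-diketone under neutral conditions, so that the C5 nucleophile is unveiled only immediately before the key step.

Step 10
Reactants: 15 (2E,4R,5Z)-4-{[(tert-butyldimethylsilyl)oxy]methyl}-4,5,8-trimethyl-7,9-dioxodeca-2,5-dienal
Product: 17 trans-fused decalin bis-enone (ring A 2-en-4-one; ring B 8-methyl-7-en-6-one; C9 bears Me and CH2OTBS), via Michael adduct 16 (not isolated)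
Conditions: (R)-2-[diphenyl(trimethylsilyloxy)methyl]pyrrolidine (20 mol%), PhCO2H (20 mol%), toluene, 0 °C to rt; then pyrrolidine (30 mol%), AcOH (30 mol%), 4 Å MS, 45 °C
Reagents that add atoms: none
Why: The enal forms an iminium ion and the 2-methyl-1,3-diketone, as its hydrogen-bonded cis-enol, adds through C5 to C10 (Michael addition, 16); the C4 acetyl group then condenses through its methyl carbon C3 with the freed C2 aldehyde (amine-catalysed aldol addition and loss of water). The closest known reaction type is the amine-catalysed Michael/aldol-condensation (Robinson-type, 3+3) synthesis of cyclohexenones from 1,3-dicarbonyl compounds and enals, here with the Michael step made intramolecular. Ring B closes 6-exo-trig (C5 onto C10 of the exocyclic C10=C1 bond) and ring A closes 6-(enolexo)-exo-trig (C3 onto C2=O) followed by elimination. C10 is set by attack on its Re face, which the shielding group of the (R)-catalyst enforces and which matches the substrate's own chair-like closure (enal arm equatorial, the larger CH2OTBS group of the preset C9 centre anti to the forming bond, C9 methyl axial). C5 is set by the chelated cis-enol, which holds C4 syn to the C6 carbonyl so that the acetyl group ends equatorial and the methyl axial; C4 and C1 are then trans on ring B and the aldol closure should give the trans-decalin. The step needs regioselectivity among several enolisable positions, and ring size secures it: C1 onto either ketone would close a four-membered ring, C5 has no second hydrogen for condensation, the iminium ion forms only at the aldehyde, and the only other six-membered closure (C17 onto C2, bridged) needs slow γ-enolisation of the hindered enone.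

Step 11
Reactants: 17 trans-fused decalin bis-enone
Product: 19 ring A enol triflate (C3=C4–OTf) of the ring B enone, via lithium enolate 18 (not isolated)
Conditions: LiBH(s-Bu)3 (L-Selectride, 1.05 equiv), THF, −78 °C; then PhNTf2, −78 to 0 °C
Reagents that add atoms: N-phenylbis(trifluoromethanesulfonimide), O=S(=O)(N(c1ccccc1)S(=O)(=O)C(F)(F)F)C(F)(F)F
Why: Reductive triflation: the hindered hydride adds 1,4 only to the β-unsubstituted ring A enone (the ring B enone is β,β-disubstituted with a neopentyl carbonyl) and the regiodefined enolate is trapped on oxygen; no stereocentre is formed.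

Step 12
Reactants: 19 ring A enol triflate of the ring B enone
Product: 20 allylic alcohol with the 6-OH on the upper face
Conditions: NaBH4, CeCl3·7H2O, MeOH, −20 °C
Reagents that add atoms: none
Why: Luche 1,2-reduction; hydride should enter C6 from the lower face, anti to the axial C5 methyl on the neighbouring carbon, giving the equatorial 6-OH cis to that methyl.

Step 13
Reactants: 20 allylic alcohol with the 6-OH on the upper face
Product: 21 allylic 6-acetate
Conditions: Ac2O, DMAP, pyridine, CH2Cl2, rt
Reagents that add atoms: acetic anhydride, CC(=O)OC(C)=O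
Why: Standard acylation of a secondary alcohol with retention at C6.

Step 14
Reactants: 21 allylic 6-acetate
Product: 22 6-acetoxy-7,8-diol with both hydroxyls on the lower face
Conditions: OsO4 (10 mol%), NMO, acetone–H2O (5:1), rt
Reagents that add atoms: osmium tetroxide, O=[Os](=O)(=O)=O; N-methylmorpholine N-oxide (terminal oxidant), C[N+]1([O-])CCOCC1
Why: Catalytic syn-dihydroxylation; the lower face of C7=C8 is anti to the allylic acetoxy group and to the axial C9 and C5 methyls, and the electron-poor enol triflate should not react.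

Step 15
Reactants: 22 6-acetoxy-7,8-diol
Product: 23 6-acetate 7-isobutyrate with free tertiary 8-OH
Conditions: (i-PrCO)2O, DMAP (cat.), Et3N, CH2Cl2, 0 °C
Reagents that add atoms: isobutyric anhydride, CC(C)C(=O)OC(=O)C(C)C
Why: Acylation of the secondary equatorial 7-OH; the tertiary axial 8-OH is too hindered to react under these conditions.

Step 16
Reactants: 23 6-acetate 7-isobutyrate enol triflate
Product: 24 ring A 4-methyl-3-ene
Conditions: Me4Sn, Pd(PPh3)4 (5 mol%), LiCl, DMF, 80 °C
Reagents that add atoms: tetramethylstannane, C[Sn](C)(C)C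
Why: Stille methylation of an enol triflate under neutral conditions that tolerate the esters, the free tertiary alcohol and the silyl ether; it is placed after step 14 so that no second electron-rich alkene competes in the osmylation.

Step 17
Reactants: 24 ring A 4-methyl-3-ene
Product: 25 primary C11 alcohol
Conditions: HF·pyridine, pyridine, THF, 0 °C to rt
Reagents that add atoms: none
Why: Buffered, non-basic desilylation of the primary TBS ether, chosen to avoid acyl migration among the C6–C8 oxygens.

Step 18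
Reactants: 25 primary C11 alcohol
Product: 26 C11 aldehyde
Conditions: Dess–Martin periodinane, NaHCO3, CH2Cl2, rt
Reagents that add atoms: none
Why: Dess–Martin oxidation of a neopentyl primary alcohol; the aldehyde has no α-hydrogen and the tertiary 8-OH is inert.

Step 19
Reactants: 26 C11 aldehyde
Product: 27 (E)-alkenylboronic acid pinacol ester (C11=C12–Bpin)
Conditions: CrCl2 (8 equiv), Cl2CHBpin (2 equiv), LiI (4 equiv), THF, rt
Reagents that add atoms: 2-(dichloromethyl)-4,4,5,5-tetramethyl-1,3,2-dioxaborolane, ClC(Cl)B1OC(C)(C)C(C)(C)O1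
Why: Takai–Utimoto borylolefination; the geminal dichromium reagent adds to the aldehyde and eliminates to the E-alkene, and the reagent tolerates esters and free hydroxyl.

Step 20
Reactants: 27 (E)-alkenylboronic acid pinacol ester; 28 4-bromofuran-2(5H)-one
Product: 29 CNP0207114.1
Conditions: Pd(dppf)Cl2 (5 mol%), K3PO4, THF–H2O (10:1), 40 °C
Reagents that add atoms: none
Why: Suzuki–Miyaura coupling of an alkenylboronate with a β-bromo butenolide (a vinylogous acyl bromide, fast in oxidative addition) with retention of the E geometry.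

**Compound list**
1 | (E)-3-methylpent-2-en-4-yn-1-ol | C#C/C(C)=C/CO | starting material
2 | [(2R,3R)-3-ethynyl-3-methyloxiran-2-yl]methanol | C#C[C@@]1(C)O[C@@H]1CO | intermediate
3 | tert-butyl{[(2R,3R)-3-ethynyl-3-methyloxiran-2-yl]methoxy}dimethylsilane | C#C[C@@]1(C)O[C@@H]1CO[Si](C)(C)C(C)(C)C | intermediate
4 | (2R)-2-{[(tert-butyldimethylsilyl)oxy]methyl}-2-methylbut-3-ynal | C#C[C@](C)(CO[Si](C)(C)C(C)(C)C)C=O | intermediate
5 | (1,3-dioxolan-2-ylmethyl)triphenylphosphonium bromide | [Br-].C(C1OCCO1)[P+](c1ccccc1)(c1ccccc1)c1ccccc1 | starting material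
6 | tert-butyl{[(2R)-2-[2-(1,3-dioxolan-2-yl)ethenyl]-2-methylbut-3-yn-1-yl]oxy}dimethylsilane (E/Z mixture) | C#C[C@](C)(CO[Si](C)(C)C(C)(C)C)C=CC1OCCO1 | intermediate
7 | N-methoxy-N-methylpropanamide | CCC(=O)N(C)OC | starting material
8 | lithium acetylide of 6 | [Li]C#C[C@](C)(CO[Si](C)(C)C(C)(C)C)C=CC1OCCO1 | intermediate
9 | (6R)-6-{[(tert-butyldimethylsilyl)oxy]methyl}-8-(1,3-dioxolan-2-yl)-6-methyloct-7-en-4-yn-3-one | CCC(=O)C#C[C@](C)(CO[Si](C)(C)C(C)(C)C)C=CC1OCCO1 | intermediate
10 | (4Z,6R)-6-{[(tert-butyldimethylsilyl)oxy]methyl}-8-(1,3-dioxolan-2-yl)-5,6-dimethylocta-4,7-dien-3-one | CCC(=O)/C=C(/C)[C@](C)(CO[Si](C)(C)C(C)(C)C)C=CC1OCCO1 | intermediate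
11 | acetaldehyde | CC=O | starting material
12 | lithium enolate of 10 (enolate towards the ethyl group) | CC=C(O[Li])/C=C(/C)[C@](C)(CO[Si](C)(C)C(C)(C)C)C=CC1OCCO1 | intermediate
13 | (5Z,7R)-7-{[(tert-butyldimethylsilyl)oxy]methyl}-9-(1,3-dioxolan-2-yl)-2-hydroxy-3,6,7-trimethylnona-5,8-dien-4-one (mixture at C2 and C3) | CC(O)C(C)C(=O)/C=C(/C)[C@](C)(CO[Si](C)(C)C(C)(C)C)C=CC1OCCO1 | intermediate
14 | (2E,4R,5Z)-4-{[(tert-butyldimethylsilyl)oxy]methyl}-9-hydroxy-4,5,8-trimethyl-7-oxodeca-2,5-dienal (mixture at C8 and C9) | CC(O)C(C)C(=O)/C=C(/C)[C@](C)(CO[Si](C)(C)C(C)(C)C)/C=C/C=O | intermediate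
15 | (2E,4R,5Z)-4-{[(tert-butyldimethylsilyl)oxy]methyl}-4,5,8-trimethyl-7,9-dioxodeca-2,5-dienal | CC(=O)C(C)C(=O)/C=C(/C)[C@](C)(CO[Si](C)(C)C(C)(C)C)/C=C/C=O | intermediate
16 | Michael adduct: ring B 8-methyl-7-en-6-one with Me and acetyl on C5, CH2CHO on C10, Me and CH2OTBS on C9; C5, C9, C10 as in the target | O=C1C=C(C)[C@](C)(CO[Si](C)(C)C(C)(C)C)[C@@H](CC=O)[C@]1(C)C(C)=O | intermediate
17 | trans-fused decalin bis-enone: ring A 2-en-4-one, ring B 8-methyl-7-en-6-one; 5-Me and 9-Me on the upper face, H-10 and C11H2OTBS on the lower face | O=C1C=C(C)[C@](C)(CO[Si](C)(C)C(C)(C)C)[C@H]2CC=CC(=O)[C@]12C | intermediate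
18 | lithium enolate (C3=C4–OLi) from conjugate reduction of 17 | O=C1C=C(C)[C@](C)(CO[Si](C)(C)C(C)(C)C)[C@H]2CCC=C(O[Li])[C@]12C | intermediate
19 | enol triflate (C3=C4–OTf) with ring B 8-methyl-7-en-6-one | O=C1C=C(C)[C@](C)(CO[Si](C)(C)C(C)(C)C)[C@H]2CCC=C(OS(=O)(=O)C(F)(F)F)[C@]12C | intermediate
20 | 6-hydroxy (upper face) 7-ene enol triflate | O[C@H]1C=C(C)[C@](C)(CO[Si](C)(C)C(C)(C)C)[C@H]2CCC=C(OS(=O)(=O)C(F)(F)F)[C@]12C | intermediate
21 | 6-acetoxy 7-ene enol triflate | CC(=O)O[C@H]1C=C(C)[C@](C)(CO[Si](C)(C)C(C)(C)C)[C@H]2CCC=C(OS(=O)(=O)C(F)(F)F)[C@]12C | intermediate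
22 | 6-acetoxy-7,8-diol (7-OH and 8-OH on the lower face) enol triflate | CC(=O)O[C@H]1[C@H](O)[C@](C)(O)[C@](C)(CO[Si](C)(C)C(C)(C)C)[C@H]2CCC=C(OS(=O)(=O)C(F)(F)F)[C@]12C | intermediate
23 | 6-acetate 7-isobutyrate 8-ol enol triflate | CC(=O)O[C@H]1[C@H](OC(=O)C(C)C)[C@](C)(O)[C@](C)(CO[Si](C)(C)C(C)(C)C)[C@H]2CCC=C(OS(=O)(=O)C(F)(F)F)[C@]12C | intermediate
24 | 6-acetate 7-isobutyrate 8-ol with ring A 4-methyl-3-ene and C11H2OTBS | CC(=O)O[C@H]1[C@H](OC(=O)C(C)C)[C@](C)(O)[C@](C)(CO[Si](C)(C)C(C)(C)C)[C@H]2CCC=C(C)[C@]12C | intermediate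
25 | C11 primary alcohol | CC(=O)O[C@H]1[C@H](OC(=O)C(C)C)[C@](C)(O)[C@](C)(CO)[C@H]2CCC=C(C)[C@]12C | intermediate
26 | C11 aldehyde | CC(=O)O[C@H]1[C@H](OC(=O)C(C)C)[C@](C)(O)[C@](C)(C=O)[C@H]2CCC=C(C)[C@]12C | intermediate
27 | (E)-C11=C12 alkenylboronic acid pinacol ester | CC(=O)O[C@H]1[C@H](OC(=O)C(C)C)[C@](C)(O)[C@](C)(/C=C/B3OC(C)(C)C(C)(C)O3)[C@H]2CCC=C(C)[C@]12C | intermediate
28 | 4-bromofuran-2(5H)-one | BrC1=CC(=O)OC1 | starting material
29 | CNP0207114.1: 6-acetoxy-8-hydroxy-7-isobutyryloxycleroda-3,11E,13-trien-15,16-olide | CC(=O)O[C@H]1[C@H](OC(=O)C(C)C)[C@](C)(O)[C@](C)(/C=C/C2=CC(=O)OC2)[C@H]2CCC=C(C)[C@]12C | target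

**Totals and risks**

Total step count: 20. Longest linear sequence: 20 steps (1 to 29).

Steps most likely to fail:

Step 10. Face selection at C10 may be weak, or closure may run through the non-chelated enol; either would give the C10 epimer or the cis-fused decalin, and the cascade may also stall after the Michael step. Fallback: starting from 15, the two bonds are made in separate operations with the donor activated instead of the acceptor. MgBr2·OEt2 and i-Pr2NEt in CH2Cl2 at −20 °C turn the diketone into its magnesium chelate, whose fixed U-shape controls C5 and whose reversible Michael closure should give 16 under thermodynamic control, now isolated and purified. A separate aldol condensation (pyrrolidinium acetate, toluene, 45 °C) then comes back to the route at 17. No compound outside the list is made (F0).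

Step 6. The copper allenolate may equilibrate before protonation, or the adduct may isomerise on work-up, so that the kinetic Z geometry needed for ring closure is lost. Fallback: starting from 6, the acetylide is trapped with methyl chloroformate to give methyl (4R)-4-{[(tert-butyldimethylsilyl)oxy]methyl}-6-(1,3-dioxolan-2-yl)-4-methylhex-5-en-2-ynoate F1. Me2CuLi at −78 °C adds syn to give the configurationally stable methyl (2Z,4R)-4-{[(tert-butyldimethylsilyl)oxy]methyl}-6-(1,3-dioxolan-2-yl)-3,4-dimethylhexa-2,5-dienoate F2. Me(MeO)NH·HCl with i-PrMgCl gives the (2Z,4R)-N-methoxy-N-methyl amide F3, and EtMgBr converts this to the ethyl ketone, coming back to the route at 10.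

Step 14. Osmylation of the hindered, acetoxy-deactivated trisubstituted alkene may be slow, so that acetate migration or over-oxidation competes. Fallback: oxidise at the enone stage and set C6 afterwards. Starting from 19, RuCl3 (cat.)/NaIO4 in EtOAc–MeCN–H2O at 0 °C dihydroxylates the electron-poor C7=C8 bond from the lower face to the 7,8-dihydroxy-6-ketone F4. Isobutyric anhydride/DMAP acylates the secondary 7-OH to the 7-isobutyryloxy-8-hydroxy-6-ketone F5. Me4NBH(OAc)3 in MeCN–AcOH, bound to the axial 8-OH, delivers hydride to C6 from the lower face to give the 6-alcohol (upper face) F6. Acetylation (Ac2O, DMAP, pyridine) comes back to the route at 23.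

Further compounds
F0 | step 10 | none | none
F1 | step 6 | methyl (4R)-4-{[(tert-butyldimethylsilyl)oxy]methyl}-6-(1,3-dioxolan-2-yl)-4-methylhex-5-en-2-ynoate | COC(=O)C#C[C@](C)(CO[Si](C)(C)C(C)(C)C)C=CC1OCCO1
F2 | step 6 | methyl (2Z,4R)-4-{[(tert-butyldimethylsilyl)oxy]methyl}-6-(1,3-dioxolan-2-yl)-3,4-dimethylhexa-2,5-dienoate | COC(=O)/C=C(/C)[C@](C)(CO[Si](C)(C)C(C)(C)C)C=CC1OCCO1
F3 | step 6 | (2Z,4R)-4-{[(tert-butyldimethylsilyl)oxy]methyl}-6-(1,3-dioxolan-2-yl)-N-methoxy-N,3,4-trimethylhexa-2,5-dienamide | CON(C)C(=O)/C=C(/C)[C@](C)(CO[Si](C)(C)C(C)(C)C)C=CC1OCCO1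
F4 | step 14 | 7,8-dihydroxy-6-ketone (both hydroxyls on the lower face) enol triflate | O=C1[C@H](O)[C@](C)(O)[C@](C)(CO[Si](C)(C)C(C)(C)C)[C@H]2CCC=C(OS(=O)(=O)C(F)(F)F)[C@]12C
F5 | step 14 | 7-isobutyryloxy-8-hydroxy-6-ketone enol triflate | O=C1[C@H](OC(=O)C(C)C)[C@](C)(O)[C@](C)(CO[Si](C)(C)C(C)(C)C)[C@H]2CCC=C(OS(=O)(=O)C(F)(F)F)[C@]12C
F6 | step 14 | 6-hydroxy (upper face) 7-isobutyrate 8-ol enol triflate | O[C@H]1[C@H](OC(=O)C(C)C)[C@](C)(O)[C@](C)(CO[Si](C)(C)C(C)(C)C)[C@H]2CCC=C(OS(=O)(=O)C(F)(F)F)[C@]12C
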